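**Strategy.** The seven-membered oxepane (aryl O, two arene carbons, benzylic CH2, bornane C6, C1, C2) bridges the 2-endo and 6-endo positions of a bornane. This is the pattern left when a carbon electrophile adds to C3 of α-pinene and the CMe2 bridge shifts. The route therefore disconnects the benzylic C–C and the C2–O bond to (+)-α-pinene, formaldehyde and a formyl-isovaleryl-phloroglucinol whose second ortho oxygen is capped as a methyl ether. In one operation an o-quinone methide is formed, adds to the pinene as a pinane-fused chroman, and acid then triggers a Wagner–Meerwein shift that turns this into the bornane-fused oxepane with all four stereocentres in place.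

Key step: step 3

Remark: the bornane of the target is (1R,2S,4R,6S) with the ether O at C2-endo and the benzylic CH2 at C6-endo; this maps onto (+)-(1R,5R)-α-pinene (a grade of ≥97% ee is assumed), whose C5 becomes bornane C4.

Step 1
Reactants: 1 2,4,6-trihydroxybenzaldehyde; 2 dimethyl sulfate
Product: 3 2,6-dihydroxy-4-methoxybenzaldehyde
Conditions: Me2SO4 (1.0 equiv), K2CO3 (1.0 equiv), acetone, 0 °C → rt
Reagents that add atoms: dimethyl sulfate, COS(=O)(=O)OC
Why: Williamson O-methylation; the 4-OH (para to CHO) is the most acidic hydroxyl and the only one not held in a hydrogen bond to the formyl group, so one equivalent of base and electrophile should alkylate it selectively, with any 2,4-dimethyl ether removed by chromatography.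

Step 2
Reactants: 3 2,6-dihydroxy-4-methoxybenzaldehyde; 4 3-methylbutanoyl chloride (isovaleryl chloride)
Product: 5 2,6-dihydroxy-4-methoxy-3-(3-methylbutanoyl)benzaldehyde
Conditions: TiCl4 (2.5 equiv), CH2Cl2, 0 °C → rt; 1 M HCl work-up
Reagents that add atoms: 3-methylbutanoyl chloride, CC(C)CC(Cl)=O
Why: Friedel–Crafts acylation directed ortho by the titanium phenoxide; the two free ring carbons of 3 are equivalent by symmetry, so only one regioisomer is possible, the three oxygen donors should keep the ring nucleophilic despite the formyl group (compare the second acylation of monoacylphloroglucinols), and TiCl4 at or below rt should leave the methyl ether intact.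

Step 3
Reactants: 5 2,6-dihydroxy-4-methoxy-3-(3-methylbutanoyl)benzaldehyde; 6 paraformaldehyde; 7 (+)-(1R,5R)-α-pinene
Product: 10 O-methyl ether of the target (bornane-fused benzoxepine with OMe beside the benzylic carbon), via o-quinone methide 8 (not isolated), via pinane-fused chroman 9 (not isolated)
Conditions: 6 (1.5 equiv), 7 (5 equiv), NaOAc (0.2 equiv), AcOH (1 equiv), 4 Å MS, PhMe, 90 °C; then volatiles and surplus 7 removed in vacuo, CH2Cl2, TfOH (0.5 equiv), −40 → 0 °C (one flask)
Reagents that add atoms: paraformaldehyde, C=O; (+)-α-pinene, CC1=CC[C@@H]2C[C@H]1C2(C)C
Why: 5 condenses with formaldehyde at its only free ring carbon and loses water to o-quinone methide 8, whose single heterodiene (exocyclic CH2=C–C=O on the oxygen ortho to CHO, the other ortho oxygen being the methyl ether) adds to the trisubstituted alkene of 7 in an inverse-demand hetero-Diels–Alder reaction, a known three-component reaction type of acylphloroglucinols, formaldehyde and terpene alkenes, closing the six-membered pyran of 9 by [4+2] with O on the methyl-bearing C2 and CH2 on C3, both on the face anti to the CMe2 bridge. Acid then ionises the tertiary C2–O bond of 9, which is antiperiplanar to the C1–C6 (CMe2) bond, so this bridge shifts from C1 to C2 (the classical pinanyl→bornyl Wagner–Meerwein shift, as in the conversion of α-pinene into bornyl chloride or bornyl esters; the cyclobutane expands to the second cyclopentane of the bornane), and the tethered phenol recaptures the bridged cation at the former C1 anti to the migrating bridge, a 7-exo-tet-type opening of the σ-bridged ion that closes the oxepane as the last ring. The stereocentres follow from the two bridgeheads of 7: bornane C6 from the anti-face cycloaddition, the quaternary C1 from the stereospecific suprafacial 1,2-shift, C2 (endo O) from anti capture, and C4 is pinene C5 untouched. The step needs O-regioselectivity (secured by the OMe block), migration of the CMe2 and not the CH2 bridge (secured by the antiperiplanar C1–C6 bond, the C1–C7 bond being gauche), and 1,2-shift in preference to cyclobutane fragmentation (favoured by low temperature, a non-polar medium, a non-nucleophilic counter-ion and a nucleophile held on the endo face). Release of cyclobutane strain and the slow ionisation of endo-bornyl ethers should make 10 the sink of the cation manifold.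

Step 4
Reactants: 10 O-methyl ether of the target
Product: 11 target (CNP0246493.1)
Conditions: LiCl (5 equiv), DMF, 140 °C; 1 M HCl work-up
Reagents that add atoms: none
Why: Lithium-assisted SN2 O-demethylation by chloride; the OMe is ortho to the ketone and para to the aldehyde, so the departing aryloxide is a chelated vinylogous carboxylate, whereas the secondary, neopentyl-type bornyl ether carbon cannot undergo SN2 and no acid able to ionise it is present, so the four stereocentres should be untouched.

**Compound list**
1 | 2,4,6-trihydroxybenzaldehyde | O=Cc1c(O)cc(O)cc1O | starting material
2 | dimethyl sulfate | COS(=O)(=O)OC | starting material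
3 | 2,6-dihydroxy-4-methoxybenzaldehyde | COc1cc(O)c(C=O)c(O)c1 | intermediate
4 | 3-methylbutanoyl chloride | CC(C)CC(Cl)=O | starting material
5 | 2,6-dihydroxy-4-methoxy-3-(3-methylbutanoyl)benzaldehyde | CC(C)CC(=O)c1c(O)c(C=O)c(O)cc1OC | intermediate
6 | paraformaldehyde (formaldehyde source) | C=O | starting material
7 | (+)-(1R,5R)-α-pinene (2,6,6-trimethylbicyclo[3.1.1]hept-2-ene) | CC1=CC[C@@H]2C[C@H]1C2(C)C | starting material
8 | o-quinone methide, 2-hydroxy-4-methoxy-5-methylidene-3-(3-methylbutanoyl)-6-oxocyclohexa-1,3-diene-1-carbaldehyde | C=C1C(=O)C(C=O)=C(O)C(C(=O)CC(C)C)=C1OC | intermediate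
9 | pinane-fused chroman: aryl O on pinane C2, benzylic CH2 on C3, cis-fused on the face anti to the CMe2 bridge, pinane (1S,2R,3S,5R); arene with CHO ortho to the ring O, then OH, isovaleryl, OMe | CC(C)CC(=O)c1c(O)c(C=O)c2O[C@@]3(C)[C@H]4C[C@@H](C[C@H]3Cc2c1OC)C4(C)C | intermediate
10 | O-methyl ether of the target: (1R,2S,4R,6S)-1,7,7-trimethylbicyclo[2.2.1]heptane whose 2-endo O and 6-endo CH2 are joined through the arene (1-benzoxepine); arene with CHO ortho to the ring O, OH, isovaleryl para to the ring O, OMe next to the benzylic carbon | CC(C)CC(=O)c1c(O)c(C=O)c2c(c1OC)C[C@@H]1C[C@@H]3C[C@H](O2)[C@@]1(C)C3(C)C | intermediate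
11 | target: same (1R,2S,4R,6S)-bornane-fused 1-benzoxepine with free OH in place of OMe | CC(C)CC(=O)c1c(O)c(C=O)c2c(c1O)C[C@@H]1C[C@@H]3C[C@H](O2)[C@@]1(C)C3(C)C | target

Total step count: 4. Longest linear sequence: 4 steps (1 → 3 → 5 → 10 → 11).

**Steps most likely to fail**

Step 3. In the one-flask mode, Michael addition of unreacted 5 to quinone methide 8 (methylene-bridged dimerisation) and acid-induced isomerisation of surplus 7 can consume the partners. After ionisation, the cation can also open its cyclobutane towards p-menthene products instead of undergoing the 1,2-shift. The fallback sets out from 5 and returns at 10. Compound 5 is aminomethylated (morpholine, aqueous formaldehyde from 6, EtOH, rt; Mannich reaction) to the stable Mannich base 2,6-dihydroxy-4-methoxy-3-(3-methylbutanoyl)-5-(morpholin-4-ylmethyl)benzaldehyde F1. Heating F1 with 7 in toluene at 110 °C should release 8 by loss of morpholine in the absence of free 5 and formaldehyde, and chroman 9 is now isolated and purified. Pure 9 is then rearranged in a separate flask with a catalytic chelating Lewis acid (BF3·OEt2, 20 mol %, CH2Cl2, −40 °C) that binds the formyl and ether oxygens, so that ionisation should proceed as a tight, internally returning ion pair and give 10.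

Step 2. Chelation of TiCl4 by the hydroxy-aldehyde can deactivate the ring, so that acylation stops at the aryl ester or does not start. Longer exposure invites cleavage of the methyl ether or protodeformylation. The fallback sets out from 3 and returns at 5. O-acylation with 4 (1 equiv, pyridine, CH2Cl2, 0 °C) should give the mono-ester 2-formyl-3-hydroxy-5-methoxyphenyl 3-methylbutanoate F2. Photo-Fries rearrangement (254 nm, MeCN, rt) follows: the acyl radical of the caged pair recombines at the ortho or the para carbon of the phenoxyl partner. These are the two symmetry-equivalent free positions, so both paths should converge on 5 without any Lewis acid.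

Step 4. At 140 °C, dealkylation at the doubly ortho-substituted methoxy group may be slow, and amine from thermal breakdown of DMF can condense with the formyl group. The fallback goes from 10 directly to 11 and makes no new compound (F0). It changes the mode of activation to chelation-directed Lewis-acid demethylation: BCl3 (3 equiv), CH2Cl2, −78 → −20 °C, then aqueous work-up. Boron bound to the ketone oxygen should activate only the neighbouring OMe towards chloride at low temperature. The secondary endo-bornyl ether, which can ionise only through the strained pinanyl pathway, should persist.

**Further compounds**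
F1 | step 3 | 2,6-dihydroxy-4-methoxy-3-(3-methylbutanoyl)-5-(morpholin-4-ylmethyl)benzaldehyde | CC(C)CC(=O)c1c(O)c(C=O)c(O)c(CN2CCOCC2)c1OC
F2 | step 2 | 2-formyl-3-hydroxy-5-methoxyphenyl 3-methylbutanoate | CC(C)CC(=O)Oc1cc(OC)cc(O)c1C=O
F0 | step 4 | none | none
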